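## Structural features

The target 44 is a germacranolide: a ten-membered carbocycle (C1–C10) in which an oxygen bridge from C3 to C10 turns C10–C1(=O)–C2=C3–O into a 3(2H)-furanone, and in which C6 and C7 carry an α-methylene-γ-butyrolactone (C11, C12, C13; lactone oxygen on C6). The furanone C2=C3 bond is cross-conjugated with the Z trisubstituted C4(Me)=C5 alkene, and C2=C3 is trans within the ten-membered ring. Five stereocentres are contiguous, C6–C7–C8–C9–C10 (6S,7S,8S,9R,10R): C10 is quaternary (methyl, bridge oxygen, ketone carbon), C9 bears a free hydroxyl and C8 the isovalerate; the C6–O and C7–C11 bonds are cis on the C5–C8 segment. Fragile groups are the methylene lactone (Michael acceptor), the hydroxy ester pair at C8/C9 (acyl migration, β-elimination), the allylic C6–O bond and the base-sensitive vinylogous ester of the furanone. The real difficulty is the medium ring with its transannular bridge, the hindered C1–C10 bond that joins two oxygenated carbons, and the differentiation of the C8 and C9 oxygens. The key step uses two features: C3–C8, with the Z C4(Me)=C5 alkene and the three-carbon branch on C7, is the ring of carvone, and C1 and C10 each lie two atoms away from the adjacent ring carbons C3 and C8. They can therefore be the outer termini of two 2-alkoxyalkenyl groups on C3 and C8, and a [3,3] shift exchanges the C3–C8 bond for the C1–C10 bond.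

## Logic of the disconnections

44 to 43: the C12–O(C6) and C11–C12 bonds are cut, C12 leaving as carbon monoxide. This postpones the electrophilic methylene lactone to the last step and reduces the lactone to a vinyl triflate next to a free C6 hydroxyl. The forward step needs palladium to insert into the triflate in the presence of the furanone, and it needs the C6 hydroxyl cis to the C7 branch.

43 to 40 (through 42): the C11–O triflate bond and the two silyl ethers are removed, leaving a methyl ketone. The three-carbon lactone unit becomes the two-carbon acetyl group that ozonolysis of carvone provides. The forward step demands kinetic enolization on the methyl side without touching the ester or the C7 hydrogen.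

40 to 37 (through 39 and 38): the furanone O–C3 bond is cut and C1 is taken back to a protected alcohol, with the acetyl group re-masked as its ketal. This exposes a C2=C3 methyl enol ether and two 4-methoxybenzyl ethers on C1 and C10, which are exactly what a sigmatropic shift of two enol ethers delivers. The forward steps demand an oxidant that removes both benzyl groups without destroying the dienol ether, then selective oxidation of the allylic C1 alcohol.

37 to 31 (through 35 and 34, with 36): the ester C–O bond, the C8 carbinol hydrogen and the C9 oxygen are removed. The C8/C9 pair simplifies to one ketone with a methylene neighbour, and the two oxygens are introduced one after the other, so they are never equivalent. The forward steps must control regiochemistry of enolization and the configuration at C9 and C8.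

31 to 28: the C1–C10 bond is cut and the C3–C8 bond is formed in the retrosynthetic sense, contracting the ten-membered ring to a cyclohexene with alkenyl groups on C3 and C8. The ring, the quaternary C10 and the Z C4=C5 alkene are traded for two carbonyl additions to a six-membered ring. The forward step needs one chair transition state to dominate and a Z propenyl ether, so that C10 is formed with the right configuration.

28 to 23 and 26: the C8–C9 bond is cut (ketone plus alkenyl metal). This separates the four-carbon C9/C10/C14/O unit. The forward step is an addition to a hindered, enolizable ketone, with retention of the Z geometry of the reagent.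

23 to 14 and 17 (through 22, 21 and 20): the C3–C2 bond, the O-methyl bond and the C8 oxidation level are taken back. The enol ether on C3 comes from an alkoxyacetylide and the C8 ketone from a protected alcohol, so a 1,2-diketone (which would enolize through C7) is never formed. The forward steps need addition anti to the C7 branch and a trans reduction of the alkyne.

14 to 4 (through 11, 10, 9, 8 and 5): the C8–O and C6–O bonds are removed, leaving the bare enone. The C6 oxygen must end cis to the C7 branch, which an electrophilic oxygenation cannot give directly, so the forward sequence is anti oxygenation followed by inversion.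

4 to 1 (through 3): the ketal is removed and the acetyl carbonyl is traced to the isopropenyl group. C7 is then the stereocentre of a commercial terpene. The forward steps need chemoselective ozonolysis and ketalization in the presence of the enone.

26 to 24 and 15, and 17 to 15 and 16: both enol ether reagents come from the same alcohol by C–O bond formation to a two-carbon or a three-carbon alkyne equivalent. The forward steps rely on anti addition of an alkoxide to a haloalkyne and on addition–elimination at a chloroalkene.

## Other disconnections considered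

Alternative 1: The cut is the C8=C9 bond, taken as an alkene, so that the open diene A1 holds the finished methylene lactone on one side and the finished furanone on the other. Forward, the second-generation Grubbs catalyst would close the ten-membered ring to the triene A2, and the C8 and C9 oxygens would follow by epoxidation and opening at C8 with isovalerate. In its favour: the two heterocycles are built separately and joined late, the Z geometry of C8=C9 is the one a ten-membered ring prefers, few protecting groups are needed, and the neopentyl C9 steers a carboxylate to C8. On convergence and step economy it is the better plan. Against it here: the closure of a ten-membered ring by metathesis fights transannular strain with no pre-organization, the vinyl group on the quaternary C10 next to a ketone initiates slowly, the exocyclic methylene of the lactone is a further metathesis partner, and oligomerization competes. The quaternary C10 and the Z C4=C5 alkene, which the chosen plan takes from chirality transfer and from the carvone ring, need separate solutions. The facial selectivity of the epoxidation and the exposure of a Michael-accepting lactone to a carboxylate are open questions. Mechanistically, a reversible, strain-opposed closure stands against an irreversible, charge-accelerated enlargement of an existing ring.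

Alternative 2: The cuts are C7–C11 and C8–O together, the isoxazoline A4 being a masked β-hydroxy ketone. Forward, NaOCl would oxidize the aldoxime A3 to a nitrile oxide that adds across the Z C7=C8 alkene. In its favour: the intramolecular dipolar cycloaddition is concerted and suprafacial, and the tether from the C6 oxygen forces a cis ring fusion. The relative configuration of C6, C7 and C8 is therefore set more securely than by the hydride reduction of the chosen plan; on this point it is the better plan. The oxolane ring of the lactone is also formed at once. Against it here: it presupposes the furanone-bridged ten-membered ring with a Z C7=C8 alkene and the C9 carbinol, so the ring and C10, the hard part, are not addressed. After A4 there remain N–O cleavage beside a furanone and an alkene, methylenation at C11, oxidation of the C12 ether methylene to the lactone carbonyl, and acylation of a C8 hydroxyl β to a ketone. On step economy after the key step the chosen plan, with one carbonylation, is shorter.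

Alternative 3: The cut is C2–C3 (with the furanone C3–O bond), leading back to the nine-membered lactone A5, in which the C10 oxygen is acylated by the C3 carboxyl and C10 carries an acetyl group. Forward, LiN(SiMe3)2 would form the methyl ketone enolate, C2 would attack the lactone carbonyl through a five-membered transition state, the acyl group would move from oxygen to carbon, and acid would close the furanone to give A6. In its favour: it is a ring enlargement like the chosen step and shares its entropic advantage (equal on this point). It also reaches the furanone oxidation level in one operation, where the chosen plan needs deprotection, oxidation and acid (better on this point). Against it here: A5 is a nine-membered Z enoate closed onto a tertiary alcohol, a difficult lactonization, and must already hold all five stereocentres. Its conjugated carbonyl is a weak electrophile, and the butyrolactone offers competing acidic protons. After A6 the lactone must be methylenated under basic conditions beside the furanone, and the C8/C9 diol freed from the acetonide must be acylated at C8 only; the chosen plan avoids this by introducing the two oxygens stepwise. Step economy is comparable after the key step and unfavourable before it.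

Key step: step 16

Remark: germacrane numbering of 44 is used for every intermediate (C3–C8 are the six ring carbons from carvone, C11/C13 the acetyl carbons, C12 comes from CO); "branch" means the C7 (2-methyl-1,3-dioxolan-2-yl) group and cis/trans on the six-membered ring refer to it; PMB = 4-methoxybenzyl, TIPS = triisopropylsilyl, TES = triethylsilyl, TBS = tert-butyldimethylsilyl.

Remark: the two alkenyl groups of 28 are placed cis and the propenyl ether Z, because an acetylide should enter C3 anti to the branch; a trans arrangement with an E propenyl ether would map onto 44 equally well through a chair but would require the C3 nucleophile to enter syn to the branch. C1 of 31 is a transient stereocentre, erased at 39.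

## Route

Step 1
Reactants: 1 (S)-carvone
Product: 3 (5S)-5-acetyl-2-methylcyclohex-2-en-1-one, via methoxy hydroperoxide 2 (not isolated)
Conditions: O3, CH2Cl2/MeOH, −78 °C; Me2S, −78 °C to rt
Reagents that add atoms: ozone, [O-][O+]=O
Why: Ozone attacks the electron-rich 1,1-disubstituted alkene far faster than the conjugated enone; methanol traps the carbonyl oxide as 2 and Me2S reduces it (ozonolysis). No stereocentre is formed and C7 is untouched.

Step 2
Reactants: 3 (5S)-5-acetyl-2-methylcyclohex-2-en-1-one
Product: 4 (5S)-2-methyl-5-(2-methyl-1,3-dioxolan-2-yl)cyclohex-2-en-1-one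
Conditions: Me3SiOCH2CH2OSiMe3, Me3SiOTf (cat.), CH2Cl2, −78 °C
Reagents that add atoms: 1,2-bis(trimethylsilyloxy)ethane, C[Si](C)(C)OCCO[Si](C)(C)C
Why: Silyl-triflate-catalysed dioxolane formation at low temperature discriminates the saturated methyl ketone from the less basic conjugated ketone (chemoselective ketalization).

Step 3
Reactants: 4 (5S)-2-methyl-5-(2-methyl-1,3-dioxolan-2-yl)cyclohex-2-en-1-one
Product: 5 extended trimethylsilyl dienol ether of 4 (C3–OSiMe3; C3=C4 and C5=C6 double bonds)
Conditions: MeMgBr, FeCl3 (cat.), Et2O, −20 °C; Me3SiCl, Et3N, DMPU, −20 °C to rt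
Reagents that add atoms: chlorotrimethylsilane, C[Si](C)(C)Cl
Why: The iron-catalysed methylmagnesium base removes the γ-proton at C6 and gives the extended (thermodynamic) dienolate, which is O-silylated; this provides the s-cis ring diene needed for 1,4-oxygenation.

Step 4
Reactants: 5 extended trimethylsilyl dienol ether of 4
Product: 8 trans-γ-hydroxy enone (C6–OH trans to the branch), via endoperoxide 6 (not isolated), via hydroperoxy enone 7 (not isolated)
Conditions: O2, hν, tetraphenylporphyrin (cat.), CH2Cl2, −78 °C; MeOH, PPh3, −78 °C to rt
Reagents that add atoms: dioxygen, O=O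
Why: Singlet oxygen adds [4+2] across C3/C6 of the ring diene on the face opposite the branch (6); methanolysis of the silyl peroxyketal opens it to 7 and PPh3 reduces the hydroperoxide. The C6 oxygen is thereby set trans to the branch (photooxygenation of a silyl dienol ether).

Step 5
Reactants: 8 trans-γ-hydroxy enone
Product: 9 cis-γ-chloroacetoxy enone (C6–O cis to the branch)
Conditions: ClCH2CO2H, PPh3, DIAD, toluene, 0 °C to rt
Reagents that add atoms: chloroacetic acid, OC(=O)CCl
Why: Mitsunobu esterification inverts C6 by SN2 displacement of the alkoxyphosphonium group, giving the C6–O bond cis to the branch as the lactone requires. The equatorial leaving group has no antiperiplanar hydrogen, which disfavours elimination.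

Step 6
Reactants: 9 cis-γ-chloroacetoxy enone
Product: 10 cis-γ-hydroxy enone (C6–OH cis to the branch)
Conditions: K2CO3 (cat.), MeOH, 0 °C
Reagents that add atoms: none
Why: Chloroacetates are cleaved by methanol under very mild base, so the enone and ketal are left alone (transesterification); C6 is not touched.

Step 7
Reactants: 10 cis-γ-hydroxy enone
Product: 11 C6 triisopropylsilyl ether of 10
Conditions: i-Pr3SiOTf, 2,6-lutidine, CH2Cl2, −78 to 0 °C
Reagents that add atoms: triisopropylsilyl triflate, CC(C)[Si](C(C)C)(C(C)C)OS(=O)(=O)C(F)(F)F
Why: The silyl triflate silylates the hindered allylic alcohol at low temperature without ketal exchange; TIPS is chosen because it must survive the later fluoride cleavage of a triethylsilyl ether.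

Step 8
Reactants: 11 C6 triisopropylsilyl ether of 10
Product: 14 enone with C6–OTIPS (cis) plus C8–OTES (trans to the branch), via potassium dienolate 12 (not isolated), via potassium hydroxy-enone alkoxide 13 (not isolated)
Conditions: KN(SiMe3)2, THF, −78 °C; (+)-(camphorsulfonyl)oxaziridine; Et3SiCl, −78 to 0 °C
Reagents that add atoms: (camphorsulfonyl)oxaziridine, CC1(C)C2CCC13CS(=O)(=O)N4OC34C2; chlorotriethylsilane, CC[Si](Cl)(CC)CC
Why: Kinetic deprotonation at C8 gives the cross-conjugated enolate 12, which takes oxygen from the N-sulfonyloxaziridine on the face anti to the branch (13) and is silylated in the same flask (enolate hydroxylation). The C8 configuration matters only for the next addition, because C8 later becomes a ketone.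

Step 9
Reactants: 15 4-methoxybenzyl alcohol; 16 trichloroethylene
Product: 17 (E)-1,2-dichlorovinyl 4-methoxybenzyl ether
Conditions: KH, THF, 0 °C; 16, −50 °C to rt
Reagents that add atoms: none
Why: The potassium alkoxide adds to dichloroacetylene formed in situ from trichloroethylene (elimination, then anti addition), giving the dichlorovinyl ether that serves as a stored alkoxyacetylide.

Step 10
Reactants: 17 (E)-1,2-dichlorovinyl 4-methoxybenzyl ether; 14 bis-silylated enone
Product: 20 tertiary alcohol with an (E)-2-(4-methoxybenzyloxy)vinyl group on C3 (alkenyl trans and C3–OH cis to the branch), via lithium acetylide 18 (not isolated), via lithium propargylic alkoxide 19 (not isolated)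
Conditions: 17, n-BuLi (2.05 equiv), THF, −78 to −40 °C; 14, −78 °C; NaAlH2(OCH2CH2OMe)2, −78 to 0 °C
Reagents that add atoms: none
Why: n-BuLi converts 17 into the acetylide 18 (elimination, then Cl–Li exchange). The slim acetylide adds 1,2 to the enone along the axial trajectory anti to the branch, as nucleophiles do with carvone, which sets C3. The alkoxide 19 then directs trans hydroalumination of the alkyne to the E enol ether.

Step 11
Reactants: 20 tertiary alcohol with the E enol ether on C3
Product: 21 C3 methyl ether of 20
Conditions: KN(SiMe3)2, MeI (excess), THF, −78 to 0 °C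
Reagents that add atoms: iodomethane, CI
Why: Williamson methylation of the tertiary potassium alkoxide, with MeI present from the start, should outrun 1,2-silyl migration from the C8 oxygen; the methyl ether makes the C2=C3 bond of the rearrangement product a stable enol ether.

Step 12
Reactants: 21 C3 methyl ether
Product: 22 C8 alcohol (TES removed; C8–OH trans to the branch)
Conditions: Bu4NF, THF, 0 °C
Reagents that add atoms: none
Why: Fluoride cleaves the triethylsilyl ether far faster than the triisopropylsilyl ether, and the basic medium spares the enol ether and ketal.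

Step 13
Reactants: 22 C8 alcohol
Product: 23 C8 ketone
Conditions: Dess–Martin periodinane, NaHCO3, CH2Cl2, 0 °C to rt
Reagents that add atoms: none
Why: Buffered periodinane oxidation converts the hindered secondary alcohol to the ketone without acid that would hydrolyse the enol ether; no 1,2-diketone is involved because C3 is already quaternary.

Step 14
Reactants: 24 1-propynylmagnesium bromide; 15 4-methoxybenzyl alcohol
Product: 26 (Z)-1-bromo-2-(4-methoxybenzyloxy)prop-1-ene, via 1-bromopropyne 25 (not isolated)
Conditions: NBS, THF, −78 to 0 °C; 15, KOH (cat.), DMSO, 20 °C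
Reagents that add atoms: N-bromosuccinimide, O=C1CCC(=O)N1Br
Why: Electrophilic bromination of the alkynyl Grignard gives 25. The alkoxide adds to the methyl-bearing alkyne carbon and the α-bromo vinyl anion is protonated anti, which places O and Br cis (nucleophilic anti addition to a haloalkyne).

Step 15
Reactants: 26 (Z)-1-bromo-2-(4-methoxybenzyloxy)prop-1-ene; 23 C8 ketone
Product: 28 cis-1,2-dialkenylcyclohexenol (C8–OH cis and Z-propenyl ether trans to the branch; C3–OMe cis and E-vinyl ether trans to the branch), via Z alkenyllithium 27 (not isolated)
Conditions: 26, t-BuLi (2 equiv), Et2O, −78 °C; CeCl3, THF, −78 °C; 23, −78 to −40 °C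
Reagents that add atoms: none
Why: Br–Li exchange with retention gives the internally chelated Z alkenyllithium 27. After transmetallation to cerium it adds 1,2 to the hindered, enolizable ketone (organocerium addition) from the face opposite the branch and the pseudo-axial C6 silyloxy group, which sets C8.

Step 16
Reactants: 28 cis-1,2-dialkenylcyclohexenol
Product: 31 ten-membered dienone (C8 ketone; C1–OPMB; quaternary C10–OPMB; C2=C3 methyl enol ether trans in the ring; C4=C5 cis), via potassium alkoxide 29 (not isolated), via potassium enolate 30 (not isolated)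
Conditions: KN(SiMe3)2, 18-crown-6, THF, −78 to 0 °C; AcOH, −78 °C
Reagents that add atoms: none
Why: The base converts 28 into the free alkoxide 29, whose C3–C8 bond (doubly allylic, flanked by O– and OMe) breaks while C1–C10 forms in a concerted [3,3] sigmatropic shift (anionic oxy-Cope rearrangement); the closest known reaction type is the alkoxide-accelerated ring expansion of 1,2-dialkenylcyclohexanols to cyclodecenones. The ten-membered ring is not closed by a cyclization but arises by four-atom enlargement of the cyclohexene, so the cis C4=C5 geometry is inherited. In the half-chair with the branch equatorial, the C8 alkenyl group is equatorial and the C3 alkenyl group pseudo-axial (gauche), and the chair array C1–C2–C3–C8–C9–C10 built on this conformer has the oxyanion equatorial and OMe axial. In that chair the Z propenyl ether places OPMB axial and methyl equatorial on C10, so C1 bonds to the face of C9=C10 that gives the 10R configuration of 44; the E vinyl ether puts hydrogen axial on C1 (1S, erased later). The other chair needs the branch axial and syn to OMe and an axial oxyanion, which is the basis of the expected selectivity. A competing Cope pathway is excluded because the C7 acetyl is a ketal and not an isopropenyl group. The enolate 30 is protonated cold to limit β-elimination of the C10 or C6 oxygen substituents.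

Step 17
Reactants: 31 ten-membered dienone
Product: 34 C9 tert-butyldimethylsilyloxy ketone (C9 configured as in 44), via sodium enolate 32 (not isolated), via sodium ketol alkoxide 33 (not isolated)
Conditions: NaN(SiMe3)2, THF, −78 °C; (+)-(camphorsulfonyl)oxaziridine; t-BuMe2SiOTf, −78 to −40 °C
Reagents that add atoms: (camphorsulfonyl)oxaziridine, CC1(C)C2CCC13CS(=O)(=O)N4OC34C2; tert-butyldimethylsilyl triflate, CC(C)(C)[Si](C)(C)OS(=O)(=O)C(F)(F)F
Why: NaN(SiMe3)2 removes the accessible C9 proton (the C7 hydrogen is shielded by the ketal and silyloxy groups) and gives the sodium enolate 32, the counter-ion commonly used for oxygen transfer from N-sulfonyloxaziridines. Oxygen transfer sets C9 under combined reagent and substrate control (the antipodal oxaziridine is held in reserve), and the alkoxide 33 is silylated in the same flask (enolate hydroxylation).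

Step 18
Reactants: 34 C9 silyloxy ketone
Product: 35 C8 alcohol (C8 and C9 configured as in 44)
Conditions: i-Bu2AlH, CH2Cl2, −78 °C
Reagents that add atoms: none
Why: In the open, non-chelated ketone, hydride should enter anti to the polar C9–OSi bond (1,2-induction), which gives the 8,9-trans diol monoether; the aluminium alkoxide does not promote silyl migration.

Step 19
Reactants: 35 C8 alcohol; 36 isovaleryl chloride
Product: 37 C8 isovalerate
Conditions: pyridine, DMAP (cat.), CH2Cl2, 0 °C to rt
Reagents that add atoms: none
Why: DMAP-catalysed acylation of the only free hydroxyl installs the ester with retention at C8.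

Step 20
Reactants: 37 C8 isovalerate
Product: 38 C1,C10-diol
Conditions: DDQ, CH2Cl2/pH 7 buffer, 0 °C
Reagents that add atoms: none
Why: DDQ abstracts the benzylic hydride of each 4-methoxybenzyl ether and buffered water hydrolyses the oxocarbenium ions, which frees the allylic C1 and the tertiary C10 hydroxyls (oxidative debenzylation).

Step 21
Reactants: 38 C1,C10-diol
Product: 39 C1 ketone (β-methoxy enone) with free C10 hydroxyl
Conditions: MnO2, CH2Cl2, rt
Reagents that add atoms: none
Why: MnO2 oxidizes only the allylic C1 alcohol, which is activated by the enol ether; the tertiary alcohol and the silyl ethers are inert, and the transient C1 stereocentre disappears.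

Step 22
Reactants: 39 β-methoxy enone with free C10 hydroxyl
Product: 40 furanone methyl ketone (3,10-oxygen bridge closed; C7 acetyl free)
Conditions: PPTS, acetone/H2O, 50 °C
Reagents that add atoms: water, O
Why: The C10 hydroxyl adds to the protonated vinylogous ester at C3 and methanol is expelled (5-exo closure on the oxocarbenium ion, addition–elimination), giving the 3(2H)-furanone. The same mild acid hydrolyses the dioxolane, and the silyl ethers should survive.

Step 23
Reactants: 40 furanone methyl ketone
Product: 42 vinyl triflate (C11(OTf)=C13H2), via potassium enolate 41 (not isolated)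
Conditions: N-(5-chloro-2-pyridyl)bis(trifluoromethanesulfonimide), KN(SiMe3)2, THF, −78 °C
Reagents that add atoms: N-(5-chloro-2-pyridyl)bis(trifluoromethanesulfonimide), Clc1ccc(nc1)N(S(=O)(=O)C(F)(F)F)S(=O)(=O)C(F)(F)F
Why: Kinetic deprotonation on the methyl side (41) and immediate O-sulfonylation by the reactive triflimide at −78 °C should give the 1,1-disubstituted vinyl triflate before the enolate can equilibrate toward C7 or attack the ester.

Step 24
Reactants: 42 vinyl triflate
Product: 43 C6,C9-diol vinyl triflate
Conditions: HF·pyridine, pyridine, THF, 0 °C to rt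
Reagents that add atoms: none
Why: Buffered HF removes both silyl ethers; the ester, the furanone and the vinyl triflate are stable to it.

Step 25
Reactants: 43 C6,C9-diol vinyl triflate
Product: 44 CNP0175298.2, (6S,7S,8S,9R,10R)-9-hydroxy-8-(3-methylbutanoyloxy)-1-oxo-3,10-epoxygermacra-2,4Z,11(13)-trien-12,6-olide
Conditions: Pd(PPh3)4 (cat.), CO (1 atm), n-Bu3N, LiCl, MeCN, 60 °C
Reagents that add atoms: carbon monoxide, [C-]#[O+]
Why: Zerovalent palladium inserts into the vinyl triflate, CO inserts, and the acylpalladium is captured by the cis-disposed C6 hydroxyl (5-exo), giving the α-methylene-γ-butyrolactone (carbonylative lactonization). The C9 hydroxyl is trans-disposed and neopentyl and should not compete.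

## Compound list

1 | (S)-carvone, (5S)-2-methyl-5-(prop-1-en-2-yl)cyclohex-2-en-1-one | CC1=CC[C@@H](CC1=O)C(C)=C | starting material
2 | (5S)-5-(1-hydroperoxy-1-methoxyethyl)-2-methylcyclohex-2-en-1-one | CC1=CC[C@@H](CC1=O)C(C)(OC)OO | intermediate
3 | (5S)-5-acetyl-2-methylcyclohex-2-en-1-one | CC1=CC[C@@H](CC1=O)C(C)=O | intermediate
4 | (5S)-2-methyl-5-(2-methyl-1,3-dioxolan-2-yl)cyclohex-2-en-1-one | CC1=CC[C@@H](CC1=O)C2(C)OCCO2 | intermediate
5 | extended trimethylsilyl dienol ether of 4 (C3–OSiMe3, C3=C4, C5=C6) | C[Si](C)(C)OC1=C(C)C=C[C@@H](C1)C2(C)OCCO2 | intermediate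
6 | C3/C6 endoperoxide of 5, peroxide bridge anti to the branch | C[Si](C)(C)O[C@]12OO[C@H](C=C1C)[C@@H](C2)C3(C)OCCO3 | intermediate
7 | γ-hydroperoxy enone, C6–OOH trans to the branch | O=C1C(C)=C[C@@H](OO)[C@H](C2(C)OCCO2)C1 | intermediate
8 | γ-hydroxy enone, C6–OH trans to the branch | O=C1C(C)=C[C@@H](O)[C@H](C2(C)OCCO2)C1 | intermediate
9 | γ-chloroacetoxy enone, C6–O cis to the branch | O=C1C(C)=C[C@H](OC(=O)CCl)[C@H](C2(C)OCCO2)C1 | intermediate
10 | γ-hydroxy enone, C6–OH cis to the branch | O=C1C(C)=C[C@H](O)[C@H](C2(C)OCCO2)C1 | intermediate
11 | C6 triisopropylsilyl ether of 10 | O=C1C(C)=C[C@H](O[Si](C(C)C)(C(C)C)C(C)C)[C@H](C2(C)OCCO2)C1 | intermediate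
12 | potassium cross-conjugated dienolate of 11 (C3–OK, C3=C8) | [K+].[O-]C1=C[C@@H](C2(C)OCCO2)[C@@H](O[Si](C(C)C)(C(C)C)C(C)C)C=C1C | intermediate
13 | potassium alkoxide of the C8-hydroxy enone, C8–O trans to the branch | [K+].O=C1C(C)=C[C@H](O[Si](C(C)C)(C(C)C)C(C)C)[C@H](C2(C)OCCO2)[C@H]1[O-] | intermediate
14 | enone with C6–OTIPS (cis) and C8–OTES (trans to the branch) | O=C1C(C)=C[C@H](O[Si](C(C)C)(C(C)C)C(C)C)[C@H](C2(C)OCCO2)[C@H]1O[Si](CC)(CC)CC | intermediate
15 | 4-methoxybenzyl alcohol | COc1ccc(CO)cc1 | starting material
16 | trichloroethylene | ClC=C(Cl)Cl | starting material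
17 | (E)-1,2-dichlorovinyl 4-methoxybenzyl ether | COc1ccc(CO/C(Cl)=C\Cl)cc1 | intermediate
18 | lithium (4-methoxybenzyloxy)acetylide | COc1ccc(COC#C[Li])cc1 | intermediate
19 | lithium alkoxide of the C3 alkynyl carbinol, alkynyl trans to the branch | [Li+].CC[Si](CC)(CC)O[C@@H]1[C@@H](C2(C)OCCO2)[C@@H](O[Si](C(C)C)(C(C)C)C(C)C)C=C(C)[C@]1([O-])C#COCc3ccc(OC)cc3 | intermediate
20 | C3 tertiary alcohol with (E)-2-(4-methoxybenzyloxy)vinyl group trans to the branch, C8–OTES, C6–OTIPS | CC[Si](CC)(CC)O[C@@H]1[C@@H](C2(C)OCCO2)[C@@H](O[Si](C(C)C)(C(C)C)C(C)C)C=C(C)[C@]1(O)/C=C/OCc3ccc(OC)cc3 | intermediate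
21 | C3 methyl ether of 20 | CC[Si](CC)(CC)O[C@@H]1[C@@H](C2(C)OCCO2)[C@@H](O[Si](C(C)C)(C(C)C)C(C)C)C=C(C)[C@]1(OC)/C=C/OCc3ccc(OC)cc3 | intermediate
22 | C8 alcohol from 21, C8–OH trans to the branch | O[C@@H]1[C@@H](C2(C)OCCO2)[C@@H](O[Si](C(C)C)(C(C)C)C(C)C)C=C(C)[C@]1(OC)/C=C/OCc3ccc(OC)cc3 | intermediate
23 | C8 ketone with C3 (OMe cis, E-vinyl ether trans to the branch) and C6–OTIPS | O=C1[C@@H](C2(C)OCCO2)[C@@H](O[Si](C(C)C)(C(C)C)C(C)C)C=C(C)[C@]1(OC)/C=C/OCc3ccc(OC)cc3 | intermediate
24 | 1-propynylmagnesium bromide | CC#C[Mg]Br | starting material
25 | 1-bromopropyne | CC#CBr | intermediate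
26 | (Z)-1-bromo-2-(4-methoxybenzyloxy)prop-1-ene | COc1ccc(CO/C(C)=C\Br)cc1 | intermediate
27 | (Z)-2-(4-methoxybenzyloxy)prop-1-enyllithium | COc1ccc(CO/C(C)=C\[Li])cc1 | intermediate
28 | cis-1,2-dialkenylcyclohexenol: C8 (OH cis, Z-2-(PMBO)propenyl trans to the branch), C3 (OMe cis, E-2-(PMBO)vinyl trans), C6–OTIPS cis, C7 dioxolanyl | O[C@@]1(/C=C(/C)OCc2ccc(OC)cc2)[C@@H](C3(C)OCCO3)[C@@H](O[Si](C(C)C)(C(C)C)C(C)C)C=C(C)[C@]1(OC)/C=C/OCc4ccc(OC)cc4 | intermediate
29 | potassium alkoxide of 28 | [K+].[O-][C@@]1(/C=C(/C)OCc2ccc(OC)cc2)[C@@H](C3(C)OCCO3)[C@@H](O[Si](C(C)C)(C(C)C)C(C)C)C=C(C)[C@]1(OC)/C=C/OCc4ccc(OC)cc4 | intermediate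
30 | potassium enolate of 31 (C8–OK, C8=C9 cis in the ring) | [K+].CC(C)[Si](C(C)C)(C(C)C)O[C@H]1/C=C(/C)\C(OC)=C\[C@H](OCc2ccc(OC)cc2)[C@](C)(OCc3ccc(OC)cc3)/C=C(/[O-])[C@H]1C4(C)OCCO4 | intermediate
31 | ten-membered dienone: C8 ketone, (1S)-C1–OPMB, C10(Me)–OPMB, C2=C3(OMe) trans in the ring, C4=C5 cis, C6–OTIPS, C7 dioxolanyl; C6, C7, C10 as in 44 | CC(C)[Si](C(C)C)(C(C)C)O[C@H]1/C=C(/C)\C(OC)=C\[C@H](OCc2ccc(OC)cc2)[C@](C)(OCc3ccc(OC)cc3)CC(=O)[C@H]1C4(C)OCCO4 | intermediate
32 | sodium enolate of 31 (C8–ONa, drawn with C8=C9 cis in the ring) | [Na+].CC(C)[Si](C(C)C)(C(C)C)O[C@H]1/C=C(/C)\C(OC)=C\[C@H](OCc2ccc(OC)cc2)[C@](C)(OCc3ccc(OC)cc3)/C=C(/[O-])[C@H]1C4(C)OCCO4 | intermediate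
33 | sodium alkoxide of the C9-hydroxy ketone, C9 as in 44 | [Na+].CC(C)[Si](C(C)C)(C(C)C)O[C@H]1/C=C(/C)\C(OC)=C\[C@H](OCc2ccc(OC)cc2)[C@](C)(OCc3ccc(OC)cc3)[C@H]([O-])C(=O)[C@H]1C4(C)OCCO4 | intermediate
34 | C9–OTBS ketone | CC(C)[Si](C(C)C)(C(C)C)O[C@H]1/C=C(/C)\C(OC)=C\[C@H](OCc2ccc(OC)cc2)[C@](C)(OCc3ccc(OC)cc3)[C@H](O[Si](C)(C)C(C)(C)C)C(=O)[C@H]1C4(C)OCCO4 | intermediate
35 | C8 alcohol, C8 and C9 as in 44 | CC(C)[Si](C(C)C)(C(C)C)O[C@H]1/C=C(/C)\C(OC)=C\[C@H](OCc2ccc(OC)cc2)[C@](C)(OCc3ccc(OC)cc3)[C@H](O[Si](C)(C)C(C)(C)C)[C@@H](O)[C@H]1C4(C)OCCO4 | intermediate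
36 | isovaleryl chloride | CC(C)CC(=O)Cl | starting material
37 | C8 isovalerate of 35 | CC(C)[Si](C(C)C)(C(C)C)O[C@H]1/C=C(/C)\C(OC)=C\[C@H](OCc2ccc(OC)cc2)[C@](C)(OCc3ccc(OC)cc3)[C@H](O[Si](C)(C)C(C)(C)C)[C@@H](OC(=O)CC(C)C)[C@H]1C4(C)OCCO4 | intermediate
38 | C1,C10-diol | CC(C)[Si](C(C)C)(C(C)C)O[C@H]1/C=C(/C)\C(OC)=C\[C@H](O)[C@](C)(O)[C@H](O[Si](C)(C)C(C)(C)C)[C@@H](OC(=O)CC(C)C)[C@H]1C2(C)OCCO2 | intermediate
39 | C1 ketone (β-methoxy enone) with free C10 hydroxyl | CC(C)[Si](C(C)C)(C(C)C)O[C@H]1/C=C(/C)\C(OC)=C\C(=O)[C@](C)(O)[C@H](O[Si](C)(C)C(C)(C)C)[C@@H](OC(=O)CC(C)C)[C@H]1C2(C)OCCO2 | intermediate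
40 | furanone with C7 acetyl, C6–OTIPS, C9–OTBS, C8 isovalerate | CC(C)[Si](C(C)C)(C(C)C)O[C@H]1/C=C(/C)C2=CC(=O)[C@](C)(O2)[C@H](O[Si](C)(C)C(C)(C)C)[C@@H](OC(=O)CC(C)C)[C@H]1C(C)=O | intermediate
41 | potassium enolate of 40 (C11–OK, C11=C13) | [K+].CC(C)[Si](C(C)C)(C(C)C)O[C@H]1/C=C(/C)C2=CC(=O)[C@](C)(O2)[C@H](O[Si](C)(C)C(C)(C)C)[C@@H](OC(=O)CC(C)C)[C@H]1C(=C)[O-] | intermediate
42 | vinyl triflate of 40 | CC(C)[Si](C(C)C)(C(C)C)O[C@H]1/C=C(/C)C2=CC(=O)[C@](C)(O2)[C@H](O[Si](C)(C)C(C)(C)C)[C@@H](OC(=O)CC(C)C)[C@H]1C(=C)OS(=O)(=O)C(F)(F)F | intermediate
43 | C6,C9-diol vinyl triflate | O[C@H]1/C=C(/C)C2=CC(=O)[C@](C)(O2)[C@H](O)[C@@H](OC(=O)CC(C)C)[C@H]1C(=C)OS(=O)(=O)C(F)(F)F | intermediate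
44 | CNP0175298.2 | C=C1C(=O)O[C@H]2/C=C(/C)C3=CC(=O)[C@](C)(O3)[C@H](O)[C@@H](OC(=O)CC(C)C)[C@@H]12 | target

## Step count and least certain steps

Total step count: 25. Longest linear sequence: 23 steps from 1 (steps 1–8, 10–13, 15–25); steps 9 and 14 prepare the two enol ether reagents.

Step 16 (key step). The most likely failure is leakage through the second chair, which would erode control at C10, together with β-elimination of the C10 or C6 oxygen from the strongly basic enolate. The fallback is the neutral variant of the same shift. It sets out from 28: N-(trimethylsilyl)imidazole should give the trimethylsilyl ether F1. Thermolysis in a base-washed vessel (o-dichlorobenzene, 140–180 °C) should give the trimethylsilyl enol ether F2 without any free enolate; the conformer with the equatorial branch again decides the chair. K2CO3 in MeOH then releases the ketone, and the fallback comes back to the route at 31.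

Step 15. The most likely failure is enolization of the hindered ketone by the basic organometallic, or no addition at all. Poor facial selectivity at C8 matters less, because entry from the other face would give a carbinol with only one chair open to it, and that chair leads to the same C10 configuration. The fallback sets out from 23 and uses the slim acetylide 18 (made as in step 10), which should add to give the alkynyl carbinol F3. Syn carbocupration with MeCu·MgBr2 (from MeMgBr and CuBr·SMe2) places methyl on the oxygen-bearing alkyne carbon and copper on C9. Protonation then gives the Z propenyl ether, and the fallback comes back at 28.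

Step 17. The most likely failure is loss of regiocontrol in the deprotonation (C7 instead of C9), followed by β-elimination of the C6 silyloxy group; insufficient facial selectivity at C9 is the second concern. The fallback merges this step with step 16 and so avoids any deprotonation of the ketone. It sets out from 28; after the rearrangement the regiodefined enolate 30 is not protonated but oxidized in the same flask with the oxaziridine to the potassium alkoxide of the C9-hydroxy ketone F4, which is silylated with t-BuMe2SiOTf. The fallback comes back at 34.

Step 18. The most likely failure is poor facial selectivity of hydride delivery, because the C7 and C9 stereocentres may direct in opposite senses. The fallback sets out from 34: a hydride source that gives the C8-epimeric alcohol F5 cleanly (for example the bulky LiBH(s-Bu)3) is chosen instead. Mitsunobu esterification of F5 with isovaleric acid (PPh3, DIAD) then installs the ester with inversion, and the fallback comes back at 37.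

Step 5. The most likely failure is a slow SN2 reaction at the hindered C6 with competing elimination toward an aromatic by-product. The fallback sets out from 5: NBS in THF at −78 °C should brominate the γ-position anti to the branch and give the γ-bromo enone F6. CsO2CCH2Cl in DMF then displaces bromide with inversion, and the fallback comes back at 9.

Step 23. The most likely failure is unselective deprotonation (C7–H or the vinylogous positions of the furanone), leading to β-elimination of the isovalerate or acyl transfer. The fallback avoids enolate chemistry and sets out from 40. Methylenation under non-basic conditions (Zn, CH2Br2, TiCl4) should give the isopropenyl compound F7. Allylic oxidation (SeO2 cat., t-BuOOH) should give the allylic alcohol F8, and HF·pyridine the triol F9. TEMPO/PhI(OAc)2 then oxidizes the primary allylic alcohol and closes the lactone through the lactol, and the fallback comes back at 44.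

## Further compounds

F1 | step 16 | trimethylsilyl ether of 28 | C[Si](C)(C)O[C@@]1(/C=C(/C)OCc2ccc(OC)cc2)[C@@H](C3(C)OCCO3)[C@@H](O[Si](C(C)C)(C(C)C)C(C)C)C=C(C)[C@]1(OC)/C=C/OCc4ccc(OC)cc4
F2 | step 16 | trimethylsilyl enol ether of 31 (C8–OSiMe3, C8=C9) | CC(C)[Si](C(C)C)(C(C)C)O[C@H]1/C=C(/C)\C(OC)=C\[C@H](OCc2ccc(OC)cc2)[C@](C)(OCc3ccc(OC)cc3)/C=C(/O[Si](C)(C)C)[C@H]1C4(C)OCCO4
F3 | step 15 | C8 alkynyl carbinol (C8–C≡C–OPMB trans to the branch) | O[C@@]1(C#COCc2ccc(OC)cc2)[C@@H](C3(C)OCCO3)[C@@H](O[Si](C(C)C)(C(C)C)C(C)C)C=C(C)[C@]1(OC)/C=C/OCc4ccc(OC)cc4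
F4 | step 17 | potassium alkoxide of the C9-hydroxy ketone, C9 as in 44 | [K+].CC(C)[Si](C(C)C)(C(C)C)O[C@H]1/C=C(/C)\C(OC)=C\[C@H](OCc2ccc(OC)cc2)[C@](C)(OCc3ccc(OC)cc3)[C@H]([O-])C(=O)[C@H]1C4(C)OCCO4
F5 | step 18 | C8 epimer of 35 | CC(C)[Si](C(C)C)(C(C)C)O[C@H]1/C=C(/C)\C(OC)=C\[C@H](OCc2ccc(OC)cc2)[C@](C)(OCc3ccc(OC)cc3)[C@H](O[Si](C)(C)C(C)(C)C)[C@H](O)[C@H]1C4(C)OCCO4
F6 | step 5 | γ-bromo enone, C6–Br trans to the branch | O=C1C(C)=C[C@@H](Br)[C@H](C2(C)OCCO2)C1
F7 | step 23 | isopropenyl analogue of 40 | CC(C)[Si](C(C)C)(C(C)C)O[C@H]1/C=C(/C)C2=CC(=O)[C@](C)(O2)[C@H](O[Si](C)(C)C(C)(C)C)[C@@H](OC(=O)CC(C)C)[C@H]1C(C)=C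
F8 | step 23 | allylic alcohol from F7 (C12 hydroxymethyl) | CC(C)[Si](C(C)C)(C(C)C)O[C@H]1/C=C(/C)C2=CC(=O)[C@](C)(O2)[C@H](O[Si](C)(C)C(C)(C)C)[C@@H](OC(=O)CC(C)C)[C@H]1C(=C)CO
F9 | step 23 | desilylated triol from F8 | O[C@H]1/C=C(/C)C2=CC(=O)[C@](C)(O2)[C@H](O)[C@@H](OC(=O)CC(C)C)[C@H]1C(=C)CO
A1 | alternative 1 | open diene with vinyl groups on C7 and C10 | C=C1C(=O)O[C@@H](/C=C(/C)C2=CC(=O)[C@](C)(O2)C=C)[C@H]1C=C
A2 | alternative 1 | furanone-bridged cyclodecatriene lactone with Z C8=C9 | C=C1C(=O)O[C@H]2/C=C(/C)C3=CC(=O)[C@](C)(O3)/C=C\[C@@H]12
A3 | alternative 2 | aldoxime tethered through the C6 oxygen, Z C7=C8 alkene | ON=CCO[C@H]1/C=C(/C)C2=CC(=O)[C@](C)(O2)[C@H](O[Si](CC)(CC)CC)/C=C\1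
A4 | alternative 2 | isoxazoline-fused oxolane | N1=C2CO[C@H]3/C=C(/C)C4=CC(=O)[C@](C)(O4)[C@H](O[Si](CC)(CC)CC)[C@@H](O1)[C@@H]23
A5 | alternative 3 | nine-membered lactone with C10 acetyl group | CC(=O)[C@]1(C)OC(=O)/C(C)=C\[C@@H]2OC(=O)C[C@@H]2[C@@H]3OC(C)(C)O[C@@H]13
A6 | alternative 3 | furanone-bridged carbocycle with unmethylenated lactone and acetonide | C1C(=O)O[C@H]2/C=C(/C)C3=CC(=O)[C@](C)(O3)[C@@H]4OC(C)(C)O[C@H]4[C@@H]12
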